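**Retrosynthetic overview**
- Iriomoteolide 3a comes from its 7,8,15-tris-TBS ether by a final desilylation.
- Both rings are made in one flask from an open-chain (E)-iodoalkene/(2R)-chloro aldehyde: Ni/Cr alkenylation at C10–C11 closes the 15-membered lactone first, then the C11 alkoxide displaces the C12 chloride to close the trans-epoxide.
- The chloro aldehyde comes from the C14 ester of a western acid (C1–C10) and an eastern alcohol (C12–C23) by hydroformylation (adds C11) and organocatalytic α-chlorination (sets C12).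
- The western acid comes from a C2-symmetric bis(iodoalkene) made from L-tartrate (C7, C8) and an Evans-derived alkyl iodide (C3), joined by a desymmetrising Negishi coupling.
- The eastern alcohol comes from crotonaldehyde by kinetic resolution, Johnson–Claisen chirality transfer (C17) and Brown alkoxyallylboration (C14, C15).

Assumption: allyl methoxymethyl ether, (+)-Ipc2BOMe and both enantiomers of 2,5-diphenylpyrrolidine are taken as catalogue chemicals. Locants C1–C23 in the text are those of the target (C1 = lactone carbonyl).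

**Step 1**
Reactants: 1 diethyl (2R,3R)-2,3-dihydroxybutanedioate (diethyl L-tartrate)
Product: 2 diethyl (2R,3R)-2,3-bis[(tert-butyldimethylsilyl)oxy]butanedioate
Conditions: TBSOTf (2.4 equiv), 2,6-lutidine, CH2Cl2, 0 °C to rt
Reagents that add atoms: tert-butyldimethylsilyl triflate, CC(C)(C)[Si](C)(C)OS(=O)(=O)C(F)(F)F
Why: Silyl ether formation on both hydroxyls; the two stereocentres (later C7 and C8) come unchanged from the chiral pool.

**Step 2**
Reactants: 2 diethyl (2R,3R)-2,3-bis[(tert-butyldimethylsilyl)oxy]butanedioate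
Product: 3 (2R,3R)-2,3-bis[(tert-butyldimethylsilyl)oxy]butanedial
Conditions: i-Bu2AlH (2.1 equiv), toluene, −78 °C; MeOH, then aqueous potassium sodium tartrate; used crude
Reagents that add atoms: none
Why: Partial ester reduction at low temperature stops at the aluminium hemiacetal, which gives the dialdehyde on hydrolysis without epimerising the α-silyloxy centres.

**Step 3**
Reactants: 3 (2R,3R)-2,3-bis[(tert-butyldimethylsilyl)oxy]butanedial
Product: 4 (1E,3S,4S,5E)-3,4-bis[(tert-butyldimethylsilyl)oxy]-1,6-diiodohexa-1,5-diene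
Conditions: CrCl2 (12 equiv), CHI3 (4 equiv), THF/dioxane 1:6, 0 °C to rt
Reagents that add atoms: iodoform, IC(I)I
Why: Two-directional Takai iodo-olefination (geminal dichromium species from CHI3 and divalent chromium) turns both aldehydes into E-iodoalkenes under non-basic conditions, giving the C2-symmetric C5–C10 unit.

**Step 4**
Reactants: 5 (4S)-4-benzyl-3-propanoyl-1,3-oxazolidin-2-one; 6 tert-butyl bromoacetate
Product: 8 tert-butyl (3R)-4-[(4S)-4-benzyl-2-oxo-1,3-oxazolidin-3-yl]-3-methyl-4-oxobutanoate, via sodium Z-enolate 7 (not isolated)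
Conditions: NaN(SiMe3)2, THF, −78 °C; then 6, −78 to −40 °C
Reagents that add atoms: none
Why: Evans alkylation: the chelated Z-enolate is alkylated on the face opposite the benzyl group, which sets the methyl-bearing centre (later C3) as R in this compound.

**Step 5**
Reactants: 8 tert-butyl (3R)-4-[(4S)-4-benzyl-2-oxo-1,3-oxazolidin-3-yl]-3-methyl-4-oxobutanoate
Product: 9 tert-butyl (3R)-4-hydroxy-3-methylbutanoate
Conditions: LiBH4, MeOH (1 equiv), Et2O, 0 °C
Reagents that add atoms: none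
Why: Reductive removal of the auxiliary: the activated exocyclic imide carbonyl is reduced while the tert-butyl ester survives and resists lactonisation; the stereocentre is not touched.

**Step 6**
Reactants: 9 tert-butyl (3R)-4-hydroxy-3-methylbutanoate
Product: 10 tert-butyl (3R)-4-iodo-3-methylbutanoate
Conditions: I2, PPh3, imidazole, CH2Cl2, 0 °C to rt
Reagents that add atoms: iodine, II
Why: Appel-type iodination of the primary alcohol; the adjacent stereocentre is not involved.

**Step 7**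
Reactants: 10 tert-butyl (3R)-4-iodo-3-methylbutanoate; 4 (1E,3S,4S,5E)-3,4-bis[(tert-butyldimethylsilyl)oxy]-1,6-diiodohexa-1,5-diene (3 equiv)
Product: 12 tert-butyl (3S,5E,7S,8S,9E)-7,8-bis[(tert-butyldimethylsilyl)oxy]-10-iodo-3-methyldeca-5,9-dienoate, via alkylzinc iodide 11 (not isolated)
Conditions: Zn, LiCl, THF, 40 °C; then 4, Pd(PPh3)4 (5 mol%), THF, rt to 40 °C; excess 4 recovered
Reagents that add atoms: none
Why: Negishi sp3–sp2 coupling with retention of the E geometry; the two ends of C2-symmetric 4 are identical, so using it in excess gives a single mono-coupled product with the second iodoalkene kept for the ring closure.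

**Step 8**
Reactants: 12 tert-butyl (3S,5E,7S,8S,9E)-7,8-bis[(tert-butyldimethylsilyl)oxy]-10-iodo-3-methyldeca-5,9-dienoate
Product: 13 (3S,5E,7S,8S,9E)-7,8-bis[(tert-butyldimethylsilyl)oxy]-10-iodo-3-methyldeca-5,9-dienoic acid
Conditions: TMSOTf, 2,6-lutidine, CH2Cl2, 0 °C; aqueous work-up
Reagents that add atoms: none
Why: Silyl-triflate-mediated cleavage of the tert-butyl ester (loss of 2-methylpropene) leaves the secondary TBS ethers and the iodoalkene intact.

**Step 9**
Reactants: 14 (E)-but-2-enal (crotonaldehyde); 15 (E)-1-chlorobut-2-ene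
Product: 17 (2E,6E)-octa-2,6-dien-4-ol (racemic), via but-2-enylbarium chloride 16 (not isolated)
Conditions: BaI2, Li(C12H10) (lithium biphenylide, 2 equiv), THF, rt; 15, −78 °C; then 14, −78 °C
Reagents that add atoms: none
Why: Allylic barium addition: the reagent reacts at its α-carbon with retention of the E geometry and adds 1,2 to the enal, giving the linear dienol.

**Step 10**
Reactants: 17 (2E,6E)-octa-2,6-dien-4-ol (racemic)
Product: 18 (2E,4R,6E)-octa-2,6-dien-4-ol
Conditions: Ti(OiPr)4 (10 mol%), L-(+)-diisopropyl tartrate (15 mol%), t-BuOOH (0.6 equiv), 4 Å sieves, CH2Cl2, −20 °C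
Reagents that add atoms: none
Why: Sharpless kinetic resolution: with L-(+)-tartrate the (S)-alcohol is epoxidised fast, so the (R)-alcohol is recovered in high ee; the homoallylic alkene is not epoxidised.

**Step 11**
Reactants: 18 (2E,4R,6E)-octa-2,6-dien-4-ol
Product: 19 ethyl (3R,4E,7E)-3-methylnona-4,7-dienoate
Conditions: MeC(OEt)3, EtCO2H (cat.), 140 °C, EtOH distilled off
Reagents that add atoms: triethyl orthoacetate, CCOC(C)(OCC)OCC
Why: Johnson–Claisen rearrangement through a chair transition state with the butenyl group equatorial: suprafacial chirality transfer turns the (R)-carbinol into the (R)-methyl centre (C17) and gives the new E-alkene (C18=C19).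

**Step 12**
Reactants: 19 ethyl (3R,4E,7E)-3-methylnona-4,7-dienoate
Product: 20 (3R,4E,7E)-3-methylnona-4,7-dienal
Conditions: i-Bu2AlH (1.05 equiv), CH2Cl2, −78 °C
Reagents that add atoms: none
Why: Partial ester reduction to the aldehyde at −78 °C; the β-stereocentre is not epimerisable.

**Step 13**
Reactants: 20 (3R,4E,7E)-3-methylnona-4,7-dienal; 21 3-(methoxymethoxy)prop-1-ene (allyl methoxymethyl ether)
Product: 24 (3S,4S,6R,7E,10E)-3-(methoxymethoxy)-6-methyldodeca-1,7,10-trien-4-ol, via Z-alkoxyallylborane 22 (not isolated), via borinate 23 (not isolated)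
Conditions: 21, s-BuLi, THF, −78 °C; (+)-Ipc2BOMe; BF3·OEt2; then 20, −78 °C; NaOH, H2O2, rt
Reagents that add atoms: none
Why: Brown γ-alkoxyallylboration: the Z-alkoxyallylborane reacts through a chair transition state to give the syn-diol monoether, and the isopinocampheyl groups from (−)-α-pinene select the aldehyde face that gives 15S, hence 14S,15S.

**Step 14**
Reactants: 24 (3S,4S,6R,7E,10E)-3-(methoxymethoxy)-6-methyldodeca-1,7,10-trien-4-ol
Product: 26 (3S,4S,6R,7E,10E)-4-[(tert-butyldimethylsilyl)oxy]-6-methyldodeca-1,7,10-trien-3-ol, via silyl MOM diether 25 (not isolated)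
Conditions: TBSOTf, 2,6-lutidine, CH2Cl2, −78 to 0 °C; then TMSOTf, 2,2′-bipyridyl, 0 °C to rt; then H2O
Reagents that add atoms: tert-butyldimethylsilyl triflate, CC(C)(C)[Si](C)(C)OS(=O)(=O)C(F)(F)F
Why: Silylation of the C15 hydroxyl, then chemoselective acetal cleavage in the same flask (silyl triflate and bipyridyl convert the MOM ether into a pyridinium salt that water hydrolyses) frees the C14 hydroxyl while the TBS ether stays.

**Step 15**
Reactants: 13 (3S,5E,7S,8S,9E)-7,8-bis[(tert-butyldimethylsilyl)oxy]-10-iodo-3-methyldeca-5,9-dienoic acid; 26 (3S,4S,6R,7E,10E)-4-[(tert-butyldimethylsilyl)oxy]-6-methyldodeca-1,7,10-trien-3-ol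
Product: 27 (3S,4S,6R,7E,10E)-4-[(tert-butyldimethylsilyl)oxy]-6-methyldodeca-1,7,10-trien-3-yl (3S,5E,7S,8S,9E)-7,8-bis[(tert-butyldimethylsilyl)oxy]-10-iodo-3-methyldeca-5,9-dienoate
Conditions: 2-methyl-6-nitrobenzoic anhydride, 4-(dimethylamino)pyridine, Et3N, CH2Cl2, rt
Reagents that add atoms: none
Why: Shiina mixed-anhydride esterification at the only free hydroxyl joins the fragments and makes the future lactone C–O bond; no stereocentre is involved.

**Step 16**
Reactants: 27 the ester of step 15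
Product: 28 (4S,5S,7R,8E,11E)-5-[(tert-butyldimethylsilyl)oxy]-7-methyl-1-oxotrideca-8,11-dien-4-yl (3S,5E,7S,8S,9E)-7,8-bis[(tert-butyldimethylsilyl)oxy]-10-iodo-3-methyldeca-5,9-dienoate
Conditions: HRh(CO)(PPh3)3 (2 mol%), PPh3 (20 mol%), CO/H2 1:1 (5 bar), toluene, 50 °C
Reagents that add atoms: carbon monoxide, [C-]#[O+]
Why: Rhodium-catalysed hydroformylation acts on the single monosubstituted alkene and, because of the branching at C14, gives the linear aldehyde (adds C11); the 1,2-disubstituted alkenes and the iodoalkene react far more slowly.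

**Step 17**
Reactants: 28 the aldehyde of step 16
Product: 29 (2R,4S,5S,7R,8E,11E)-5-[(tert-butyldimethylsilyl)oxy]-2-chloro-7-methyl-1-oxotrideca-8,11-dien-4-yl (3S,5E,7S,8S,9E)-7,8-bis[(tert-butyldimethylsilyl)oxy]-10-iodo-3-methyldeca-5,9-dienoate
Conditions: N-chlorosuccinimide (1.2 equiv), (2S,5S)-2,5-diphenylpyrrolidine (10 mol%), CH2Cl2, 0 °C to rt; used at once without chromatography
Reagents that add atoms: N-chlorosuccinimide, O=C1CCC(=O)N1Cl
Why: Enamine-catalysed α-chlorination: in the enamine of the C2-symmetric pyrrolidine the near phenyl group shields one face, so chlorine is delivered to give the (2R)-chloride (C12) under catalyst control.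

**Step 18**
Reactants: 29 the chloro aldehyde of step 17
Product: 31 7,8,15-tris-O-(tert-butyldimethylsilyl)iriomoteolide 3a, via chromium alkoxide chlorohydrin 30 (not isolated)
Conditions: CrCl2 (15 equiv), NiCl2 (0.3 equiv), THF/DMF 4:1, 1.5 mM (syringe pump), rt; then KOt-Bu (excess over chromium), 0 °C, same flask
Reagents that add atoms: none
Why: Proposed new method: the iodoalkene adds oxidatively to zerovalent nickel (formed from NiCl2 by divalent chromium), transmetalates to trivalent chromium and attacks the aldehyde intramolecularly, closing the 15-membered ring with the 9E geometry kept; the Cornforth arrangement of the α-chloro aldehyde (C=O anti to C–Cl) directs attack to the 11S,12R anti-chlorohydrin alkoxide, which once released from chromium by tert-butoxide displaces chloride with inversion at C12 to give the trans (11S,12S) epoxide; the closest known chemistry is Nozaki–Hiyama–Kishi macrocyclisation, Ni/Cr coupling followed by alkoxide cyclisation onto a halide to form cyclic ethers, and Cornforth-selective alkenyl-metal addition to α-chloro aldehydes followed by base closure to trans-epoxides.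

**Step 19**
Reactants: 31 7,8,15-tris-O-(tert-butyldimethylsilyl)iriomoteolide 3a
Product: 32 iriomoteolide 3a
Conditions: Bu4NF, AcOH (1:1, excess), THF, 0 °C to rt
Reagents that add atoms: none
Why: Acetic-acid-buffered fluoride desilylation removes the three TBS ethers under near-neutral conditions that spare the vinyl epoxide and avoid acyl migration of the lactone.

**Compound list**
1 | diethyl (2R,3R)-2,3-dihydroxybutanedioate (diethyl L-tartrate) | CCOC(=O)[C@H](O)[C@@H](O)C(=O)OCC | starting material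
2 | diethyl (2R,3R)-2,3-bis[(tert-butyldimethylsilyl)oxy]butanedioate | CCOC(=O)[C@H](O[Si](C)(C)C(C)(C)C)[C@@H](O[Si](C)(C)C(C)(C)C)C(=O)OCC | intermediate
3 | (2R,3R)-2,3-bis[(tert-butyldimethylsilyl)oxy]butanedial | O=C[C@H](O[Si](C)(C)C(C)(C)C)[C@@H](O[Si](C)(C)C(C)(C)C)C=O | intermediate
4 | (1E,3S,4S,5E)-3,4-bis[(tert-butyldimethylsilyl)oxy]-1,6-diiodohexa-1,5-diene | I/C=C/[C@H](O[Si](C)(C)C(C)(C)C)[C@@H](O[Si](C)(C)C(C)(C)C)/C=C/I | intermediate
5 | (4S)-4-benzyl-3-propanoyl-1,3-oxazolidin-2-one | CCC(=O)N1[C@@H](Cc2ccccc2)COC1=O | starting material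
6 | tert-butyl bromoacetate | BrCC(=O)OC(C)(C)C | starting material
7 | sodium (Z)-enolate of 5 | C/C=C(\[O-])N1[C@@H](Cc2ccccc2)COC1=O.[Na+] | intermediate
8 | tert-butyl (3R)-4-[(4S)-4-benzyl-2-oxo-1,3-oxazolidin-3-yl]-3-methyl-4-oxobutanoate | CC(C)(C)OC(=O)C[C@@H](C)C(=O)N1[C@@H](Cc2ccccc2)COC1=O | intermediate
9 | tert-butyl (3R)-4-hydroxy-3-methylbutanoate | CC(C)(C)OC(=O)C[C@@H](C)CO | intermediate
10 | tert-butyl (3R)-4-iodo-3-methylbutanoate | CC(C)(C)OC(=O)C[C@@H](C)CI | intermediate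
11 | [(2R)-4-tert-butoxy-2-methyl-4-oxobutyl]zinc iodide | CC(C)(C)OC(=O)C[C@@H](C)C[Zn]I | intermediate
12 | tert-butyl (3S,5E,7S,8S,9E)-7,8-bis[(tert-butyldimethylsilyl)oxy]-10-iodo-3-methyldeca-5,9-dienoate | CC(C)(C)OC(=O)C[C@@H](C)C/C=C/[C@H](O[Si](C)(C)C(C)(C)C)[C@@H](O[Si](C)(C)C(C)(C)C)/C=C/I | intermediate
13 | (3S,5E,7S,8S,9E)-7,8-bis[(tert-butyldimethylsilyl)oxy]-10-iodo-3-methyldeca-5,9-dienoic acid | OC(=O)C[C@@H](C)C/C=C/[C@H](O[Si](C)(C)C(C)(C)C)[C@@H](O[Si](C)(C)C(C)(C)C)/C=C/I | intermediate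
14 | (E)-but-2-enal (crotonaldehyde) | C/C=C/C=O | starting material
15 | (E)-1-chlorobut-2-ene (crotyl chloride) | C/C=C/CCl | starting material
16 | (E)-but-2-enylbarium chloride | C/C=C/C[Ba]Cl | intermediate
17 | (2E,6E)-octa-2,6-dien-4-ol (racemic) | C/C=C/CC(O)/C=C/C | intermediate
18 | (2E,4R,6E)-octa-2,6-dien-4-ol | C/C=C/C[C@@H](O)/C=C/C | intermediate
19 | ethyl (3R,4E,7E)-3-methylnona-4,7-dienoate | C/C=C/C/C=C/[C@H](C)CC(=O)OCC | intermediate
20 | (3R,4E,7E)-3-methylnona-4,7-dienal | C/C=C/C/C=C/[C@H](C)CC=O | intermediate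
21 | 3-(methoxymethoxy)prop-1-ene (allyl methoxymethyl ether) | C=CCOCOC | starting material
22 | [(Z)-3-(methoxymethoxy)prop-2-enyl]bis(isopinocampheyl)borane, isopinocampheyl groups from (−)-α-pinene | COCO/C=C\CB([C@H]1C[C@H]2C[C@@H]([C@@H]1C)C2(C)C)[C@H]1C[C@H]2C[C@@H]([C@@H]1C)C2(C)C | intermediate
23 | bis(isopinocampheyl)borinate ester of 24 at O-4 | C/C=C/C/C=C/[C@H](C)C[C@H](OB([C@H]1C[C@H]2C[C@@H]([C@@H]1C)C2(C)C)[C@H]1C[C@H]2C[C@@H]([C@@H]1C)C2(C)C)[C@@H](OCOC)C=C | intermediate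
24 | (3S,4S,6R,7E,10E)-3-(methoxymethoxy)-6-methyldodeca-1,7,10-trien-4-ol | C/C=C/C/C=C/[C@H](C)C[C@H](O)[C@@H](OCOC)C=C | intermediate
25 | tert-butyl{[(3S,4S,6R,7E,10E)-3-(methoxymethoxy)-6-methyldodeca-1,7,10-trien-4-yl]oxy}dimethylsilane | C/C=C/C/C=C/[C@H](C)C[C@H](O[Si](C)(C)C(C)(C)C)[C@@H](OCOC)C=C | intermediate
26 | (3S,4S,6R,7E,10E)-4-[(tert-butyldimethylsilyl)oxy]-6-methyldodeca-1,7,10-trien-3-ol | C/C=C/C/C=C/[C@H](C)C[C@H](O[Si](C)(C)C(C)(C)C)[C@@H](O)C=C | intermediate
27 | (3S,4S,6R,7E,10E)-4-[(tert-butyldimethylsilyl)oxy]-6-methyldodeca-1,7,10-trien-3-yl (3S,5E,7S,8S,9E)-7,8-bis[(tert-butyldimethylsilyl)oxy]-10-iodo-3-methyldeca-5,9-dienoate | C/C=C/C/C=C/[C@H](C)C[C@H](O[Si](C)(C)C(C)(C)C)[C@@H](OC(=O)C[C@@H](C)C/C=C/[C@H](O[Si](C)(C)C(C)(C)C)[C@@H](O[Si](C)(C)C(C)(C)C)/C=C/I)C=C | intermediate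
28 | (4S,5S,7R,8E,11E)-5-[(tert-butyldimethylsilyl)oxy]-7-methyl-1-oxotrideca-8,11-dien-4-yl ester of acid 13 | C/C=C/C/C=C/[C@H](C)C[C@H](O[Si](C)(C)C(C)(C)C)[C@@H](OC(=O)C[C@@H](C)C/C=C/[C@H](O[Si](C)(C)C(C)(C)C)[C@@H](O[Si](C)(C)C(C)(C)C)/C=C/I)CCC=O | intermediate
29 | (2R,4S,5S,7R,8E,11E)-5-[(tert-butyldimethylsilyl)oxy]-2-chloro-7-methyl-1-oxotrideca-8,11-dien-4-yl ester of acid 13 | C/C=C/C/C=C/[C@H](C)C[C@H](O[Si](C)(C)C(C)(C)C)[C@@H](OC(=O)C[C@@H](C)C/C=C/[C@H](O[Si](C)(C)C(C)(C)C)[C@@H](O[Si](C)(C)C(C)(C)C)/C=C/I)C[C@@H](Cl)C=O | intermediate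
30 | dichlorochromium alkoxide of the 15-membered lactone (11S,12R)-chlorohydrin, 7,8,15-tris-TBS | C/C=C/C/C=C/[C@H](C)C[C@H](O[Si](C)(C)C(C)(C)C)[C@@H]1C[C@@H](Cl)[C@@H](O[Cr](Cl)Cl)/C=C/[C@H](O[Si](C)(C)C(C)(C)C)[C@@H](O[Si](C)(C)C(C)(C)C)/C=C/C[C@H](C)CC(=O)O1 | intermediate
31 | 7,8,15-tris-O-(tert-butyldimethylsilyl)iriomoteolide 3a | C/C=C/C/C=C/[C@H](C)C[C@H](O[Si](C)(C)C(C)(C)C)[C@@H]1C[C@@H]2O[C@H]2/C=C/[C@H](O[Si](C)(C)C(C)(C)C)[C@@H](O[Si](C)(C)C(C)(C)C)/C=C/C[C@H](C)CC(=O)O1 | intermediate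
32 | iriomoteolide 3a, (3S,7S,8S,11S,12S,14S,15S,17R) | C/C=C/C/C=C/[C@H](C)C[C@H](O)[C@@H]1C[C@@H]2O[C@H]2/C=C/[C@H](O)[C@@H](O)/C=C/C[C@H](C)CC(=O)O1 | target

**Totals**
Total step count: 19. Longest linear sequence: 11 steps (14 → 17 → 18 → 19 → 20 → 24 → 26 → 27 → 28 → 29 → 31 → 32).

**Steps most likely to fail, with fallbacks**

Step 18. Divalent chromium may reduce the C–Cl bond of the α-chloro aldehyde before the ring closes, or the ring strain may erode the Cornforth selectivity. The fallback makes the C10–C11 bond between the fragments and closes the lactone last; it sets out from 25 and 12 and comes back at 31. Hydroformylation of 25 (HRh(CO)(PPh3)3, CO/H2; no iodoalkene is present) gives the aldehyde F1, and α-chlorination as in step 17 gives the (2R)-chloro aldehyde F2. Iodine–lithium exchange on 12 (t-BuLi, 2 equiv, Et2O, −78 °C) gives the alkenyllithium F3, which adds to F2 under Cornforth control to give the anti-chlorohydrin F4. TMSOTf, 2,6-lutidine and 2,2′-bipyridyl, then water, remove the MOM ether and the tert-butyl ester to give the chlorohydrin hydroxy acid F5. KOH in EtOH closes the trans-epoxide to the epoxy seco acid F6, and Shiina macrolactonisation (2-methyl-6-nitrobenzoic anhydride, 4-(dimethylamino)pyridine, high dilution) gives 31.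

Step 16. The rhodium hydride may attack the iodoalkene or isomerise the allylic ester or the skipped diene. The fallback replaces the catalytic oxo reaction by stoichiometric hydrozirconation–carbonylation; it sets out from 27 and comes back at 28. Cp2Zr(H)Cl (THF, rt) adds only to the terminal alkene to give the alkylzirconocene chloride F7, CO (1 atm) inserts to give the acylzirconocene chloride F8, and dilute HCl releases 28.

Step 9. Activated barium is capricious, and loss of α-selectivity or E geometry would spoil the side chain. The fallback reaches the same linear dienol by allyl transfer; it sets out from 14 and comes back at 17. Acetone and but-2-enylmagnesium chloride give the γ-adduct 2,3-dimethylpent-4-en-2-ol F9. F9 and 14 with Sn(OTf)2 (10 mol%) in CH2Cl2 undergo a 2-oxonia-Cope crotyl transfer that gives 17 with the E alkene.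

**Further compounds**
F1 | step 18 | (4S,5S,7R,8E,11E)-5-[(tert-butyldimethylsilyl)oxy]-4-(methoxymethoxy)-7-methyltrideca-8,11-dienal | C/C=C/C/C=C/[C@H](C)C[C@H](O[Si](C)(C)C(C)(C)C)[C@@H](OCOC)CCC=O
F2 | step 18 | (2R,4S,5S,7R,8E,11E)-5-[(tert-butyldimethylsilyl)oxy]-2-chloro-4-(methoxymethoxy)-7-methyltrideca-8,11-dienal | C/C=C/C/C=C/[C@H](C)C[C@H](O[Si](C)(C)C(C)(C)C)[C@@H](OCOC)C[C@@H](Cl)C=O
F3 | step 18 | alkenyllithium from 12 (lithium in place of iodine at C10) | CC(C)(C)OC(=O)C[C@@H](C)C/C=C/[C@H](O[Si](C)(C)C(C)(C)C)[C@@H](O[Si](C)(C)C(C)(C)C)/C=C/[Li]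
F4 | step 18 | open-chain (11S,12R)-anti-chlorohydrin tert-butyl ester with 14-OMOM and 7,8,15-tris-TBS | C/C=C/C/C=C/[C@H](C)C[C@H](O[Si](C)(C)C(C)(C)C)[C@@H](OCOC)C[C@@H](Cl)[C@@H](O)/C=C/[C@H](O[Si](C)(C)C(C)(C)C)[C@@H](O[Si](C)(C)C(C)(C)C)/C=C/C[C@H](C)CC(=O)OC(C)(C)C
F5 | step 18 | (11S,12R)-12-chloro-11,14-dihydroxy seco acid, 7,8,15-tris-TBS | C/C=C/C/C=C/[C@H](C)C[C@H](O[Si](C)(C)C(C)(C)C)[C@@H](O)C[C@@H](Cl)[C@@H](O)/C=C/[C@H](O[Si](C)(C)C(C)(C)C)[C@@H](O[Si](C)(C)C(C)(C)C)/C=C/C[C@H](C)CC(=O)O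
F6 | step 18 | (11S,12S)-epoxy 14-hydroxy seco acid, 7,8,15-tris-TBS | C/C=C/C/C=C/[C@H](C)C[C@H](O[Si](C)(C)C(C)(C)C)[C@@H](O)C[C@@H]1O[C@H]1/C=C/[C@H](O[Si](C)(C)C(C)(C)C)[C@@H](O[Si](C)(C)C(C)(C)C)/C=C/C[C@H](C)CC(=O)O
F7 | step 16 | alkylzirconocene chloride from 27 (Cp2ZrCl at C12) | C/C=C/C/C=C/[C@H](C)C[C@H](O[Si](C)(C)C(C)(C)C)[C@@H](OC(=O)C[C@@H](C)C/C=C/[C@H](O[Si](C)(C)C(C)(C)C)[C@@H](O[Si](C)(C)C(C)(C)C)/C=C/I)CC[Zr](Cl)(C1C=CC=C1)C1C=CC=C1
F8 | step 16 | acylzirconocene chloride (C11 acyl–ZrCp2Cl) | C/C=C/C/C=C/[C@H](C)C[C@H](O[Si](C)(C)C(C)(C)C)[C@@H](OC(=O)C[C@@H](C)C/C=C/[C@H](O[Si](C)(C)C(C)(C)C)[C@@H](O[Si](C)(C)C(C)(C)C)/C=C/I)CCC(=O)[Zr](Cl)(C1C=CC=C1)C1C=CC=C1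
F9 | step 9 | 2,3-dimethylpent-4-en-2-ol | CC(C=C)C(C)(C)O
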